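**Plan**
1. The target is 3,8-dihydroxy-5,6,7,4'-tetramethoxyflavone; the retrosynthesis first removes the C3–OH bond and an 8-O-benzyl group, then cuts ring C at C4a–C4, C4–C3 and O1–C2.
2. Enabling feature: C4 is a lone carbonyl carbon between C4a of the fully substituted ring A and the C3–C2 pair that carries the anisyl ring B, and O1 is a phenolic oxygen ortho to C4a. C4 can therefore be carbon monoxide, C3–C2 a terminal aryl alkyne and ring A an ortho-iodophenol.
3. Forward, ring A is dressed first from 3,4,5-trimethoxyphenol: MOM ether, ortho-lithiation/hydroxylation, benzylation, MOM removal, iodination of the last free C–H.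
4. Ring C is then closed in one operation from the iodophenol, CO and 4-ethynylanisole; ring B arrives intact with the alkyne.
5. The 3-hydroxyl follows by C3 lithiation–borylation–oxidation, and hydrogenolysis frees the 8-hydroxyl.
6. Stereochemistry: the target has no stereocentre and no stereogenic double bond, so nothing has to be controlled.

Key step: step 6

Remark on the chemistry: flavone numbering is used (O1, C2, C3, C4, C4a, C5 to C8, C8a; ring B primed). Enaminone 13 is drawn as the E isomer expected from addition of a secondary amine; either geometry would close to the same flavone.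

Step 1
Reactants: 1 3,4,5-trimethoxyphenol
Product: 2 1,2,3-trimethoxy-5-(methoxymethoxy)benzene
Conditions: NaH, MOMCl, DMF, 0 °C to rt
Reagents that add atoms: chloromethyl methyl ether (MOMCl), COCCl
Why: Williamson-type O-alkylation of the sodium phenoxide installs the MOM acetal, which masks the phenol and serves as the directing group for step 2.

Step 2
Reactants: 2 1,2,3-trimethoxy-5-(methoxymethoxy)benzene
Product: 5 2,3,4-trimethoxy-6-(methoxymethoxy)phenol, via aryllithium 3 (not isolated), via lithium aryltrimethoxyborate 4 (not isolated)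
Conditions: n-BuLi, THF, 0 °C; B(OMe)3, −78 °C to rt; AcOH, 30% aq H2O2, 0 °C to rt
Reagents that add atoms: hydrogen peroxide, OO
Why: Directed ortho-metalation places lithium on the C–H flanked by the MOM ether and a methoxy group (the two such positions are equivalent by symmetry), and borate trapping followed by peroxide-induced 1,2-shift of the aryl group from boron to oxygen should convert the C–Li bond into C–OH.

Step 3
Reactants: 5 2,3,4-trimethoxy-6-(methoxymethoxy)phenol; 6 benzyl bromide
Product: 7 2-(benzyloxy)-3,4,5-trimethoxy-1-(methoxymethoxy)benzene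
Conditions: K2CO3, DMF, 60 °C
Reagents that add atoms: none
Why: Williamson etherification of the potassium phenoxide with a reactive benzylic bromide should proceed despite the two ortho substituents, while the acetal and the methyl ethers are inert to carbonate.

Step 4
Reactants: 7 2-(benzyloxy)-3,4,5-trimethoxy-1-(methoxymethoxy)benzene
Product: 8 2-(benzyloxy)-3,4,5-trimethoxyphenol
Conditions: conc. aq HCl (cat.), MeOH, 50 °C
Reagents that add atoms: none
Why: Acid-catalysed acetal exchange with methanol removes the MOM group, whereas benzyl and methyl aryl ethers are stable to dilute methanolic acid.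

Step 5
Reactants: 8 2-(benzyloxy)-3,4,5-trimethoxyphenol
Product: 9 2-(benzyloxy)-6-iodo-3,4,5-trimethoxyphenol
Conditions: NIS, MeCN, 0 °C to rt, dark
Reagents that add atoms: N-iodosuccinimide, O=C1CCC(=O)N1I
Why: Electrophilic aromatic iodination can only occur at the single remaining ring C–H, which is ortho to the free hydroxyl and para to a methoxy group, so a mild iodonium source without acid promoter should suffice.

Step 6
Reactants: 9 2-(benzyloxy)-6-iodo-3,4,5-trimethoxyphenol; 10 carbon monoxide; 11 4-ethynylanisole
Product: 14 8-(benzyloxy)-5,6,7-trimethoxy-2-(4-methoxyphenyl)-4H-chromen-4-one, via ynone 12 (not isolated), via enaminone 13 (not isolated)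
Conditions: PdCl2(dppf) (5 mol %), CO (20 bar), 11 (1.5 equiv), Et2NH, 120 °C
Reagents that add atoms: none
Why: PdCl2(dppf) is reduced in situ to zerovalent palladium, which inserts into the carbon–iodine bond of 9; CO insertion gives the aroylpalladium iodide (C4a–C4), and amine-assisted transfer of the alkynyl group of 11 followed by reductive elimination forms ynone 12 (C4–C3). Et2NH then adds to the ynone to give enaminone 13, and the phenolic oxygen attacks its β-carbon and expels the amine, forming O1–C2. The closest known reaction type is the palladium-catalysed carbonylative Sonogashira coupling–cyclisation of 2-iodophenols with terminal arylalkynes to flavones. Ring C closes in the 6-endo mode (6-endo-trig addition–elimination on 13) rather than by 5-exo-dig attack on 12, which would lead to the aurone; no stereocentre is created. The step needs CO insertion to precede alkynyl transfer and the aroylpalladium to be taken by the alkyne rather than by the amine: CO pressure, the absence of copper, the excess of 11 and the two ortho substituents (OH and OMe) that slow direct coupling at the arylpalladium stage should secure this. Regiochemistry in ring A is not in question, because the iodine occupies the only free carbon of 8 and the neighbouring phenolic oxygen is the only free hydroxyl.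

Step 7
Reactants: 14 8-(benzyloxy)-5,6,7-trimethoxy-2-(4-methoxyphenyl)-4H-chromen-4-one
Product: 17 8-(benzyloxy)-3-hydroxy-5,6,7-trimethoxy-2-(4-methoxyphenyl)-4H-chromen-4-one, via 3-lithioflavone 15 (not isolated), via lithium flavonyltrimethoxyborate 16 (not isolated)
Conditions: LiN(i-Pr)2, THF, −78 °C; B(OMe)3, −78 °C to rt; AcOH, 30% aq H2O2, 0 °C to rt
Reagents that add atoms: hydrogen peroxide, OO
Why: The C3–H is the only vinylic proton alpha to the carbonyl and is removed by the amide base at low temperature (known C3 lithiation of flavones); borate capture and oxidative 1,2-migration should then deliver the 3-hydroxyl without touching the aryl ethers.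

Step 8
Reactants: 17 8-(benzyloxy)-3-hydroxy-5,6,7-trimethoxy-2-(4-methoxyphenyl)-4H-chromen-4-one
Product: 18 3,8-dihydroxy-5,6,7-trimethoxy-2-(4-methoxyphenyl)-4H-chromen-4-one
Conditions: H2 (1 atm), 10% Pd/C, EtOAc–MeOH, rt
Reagents that add atoms: none
Why: Heterogeneous hydrogenolysis cleaves the benzylic C–O bond selectively, since the tetrasubstituted C2=C3 bond of the flavonol and the aryl methyl ethers should not react at ambient pressure and temperature.

**Compound list**
1 | 3,4,5-trimethoxyphenol | COc1cc(O)cc(OC)c1OC | starting material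
2 | 1,2,3-trimethoxy-5-(methoxymethoxy)benzene | COCOc1cc(OC)c(OC)c(OC)c1 | intermediate
3 | [2,3,4-trimethoxy-6-(methoxymethoxy)phenyl]lithium | [Li]c1c(OCOC)cc(OC)c(OC)c1OC | intermediate (not isolated)
4 | lithium trimethoxy[2,3,4-trimethoxy-6-(methoxymethoxy)phenyl]borate | [Li+].CO[B-](OC)(OC)c1c(OCOC)cc(OC)c(OC)c1OC | intermediate (not isolated)
5 | 2,3,4-trimethoxy-6-(methoxymethoxy)phenol | COCOc1cc(OC)c(OC)c(OC)c1O | intermediate
6 | benzyl bromide | BrCc1ccccc1 | starting material
7 | 2-(benzyloxy)-3,4,5-trimethoxy-1-(methoxymethoxy)benzene | COCOc1cc(OC)c(OC)c(OC)c1OCc1ccccc1 | intermediate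
8 | 2-(benzyloxy)-3,4,5-trimethoxyphenol | Oc1cc(OC)c(OC)c(OC)c1OCc1ccccc1 | intermediate
9 | 2-(benzyloxy)-6-iodo-3,4,5-trimethoxyphenol | Oc1c(I)c(OC)c(OC)c(OC)c1OCc1ccccc1 | intermediate
10 | carbon monoxide | [C-]#[O+] | starting material
11 | 4-ethynylanisole (1-ethynyl-4-methoxybenzene) | C#Cc1ccc(OC)cc1 | starting material
12 | 1-[3-(benzyloxy)-2-hydroxy-4,5,6-trimethoxyphenyl]-3-(4-methoxyphenyl)prop-2-yn-1-one | COc1ccc(C#CC(=O)c2c(O)c(OCc3ccccc3)c(OC)c(OC)c2OC)cc1 | intermediate (not isolated)
13 | (E)-1-[3-(benzyloxy)-2-hydroxy-4,5,6-trimethoxyphenyl]-3-(diethylamino)-3-(4-methoxyphenyl)prop-2-en-1-one | CCN(CC)/C(=C/C(=O)c1c(O)c(OCc2ccccc2)c(OC)c(OC)c1OC)c1ccc(OC)cc1 | intermediate (not isolated)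
14 | 8-(benzyloxy)-5,6,7-trimethoxy-2-(4-methoxyphenyl)-4H-chromen-4-one | COc1ccc(-c2cc(=O)c3c(OC)c(OC)c(OC)c(OCc4ccccc4)c3o2)cc1 | intermediate
15 | [8-(benzyloxy)-5,6,7-trimethoxy-2-(4-methoxyphenyl)-4-oxo-4H-chromen-3-yl]lithium | COc1ccc(-c2oc3c(OCc4ccccc4)c(OC)c(OC)c(OC)c3c(=O)c2[Li])cc1 | intermediate (not isolated)
16 | lithium [8-(benzyloxy)-5,6,7-trimethoxy-2-(4-methoxyphenyl)-4-oxo-4H-chromen-3-yl]trimethoxyborate | [Li+].COc1ccc(-c2oc3c(OCc4ccccc4)c(OC)c(OC)c(OC)c3c(=O)c2[B-](OC)(OC)OC)cc1 | intermediate (not isolated)
17 | 8-(benzyloxy)-3-hydroxy-5,6,7-trimethoxy-2-(4-methoxyphenyl)-4H-chromen-4-one | COc1ccc(-c2oc3c(OCc4ccccc4)c(OC)c(OC)c(OC)c3c(=O)c2O)cc1 | intermediate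
18 | 3,8-dihydroxy-5,6,7-trimethoxy-2-(4-methoxyphenyl)-4H-chromen-4-one | COc1ccc(-c2oc3c(O)c(OC)c(OC)c(OC)c3c(=O)c2O)cc1 | target

**Step count**
Total: 8 steps. Longest linear sequence: 8 steps, from 1 to 18.

**Steps most likely to fail**

Step 6. The arylpalladium species may take up the alkyne before CO, which after cyclisation would give a 2-arylbenzofuran. The aroylpalladium may also be intercepted by the amine, or part of the ynone may close in the 5-exo mode. The fallback sets out from 9 and brings in the carbonyl carbon and the alkyne in separate operations. Aminocarbonylation of 9 with N,O-dimethylhydroxylamine hydrochloride (Pd(OAc)2, Xantphos, Et3N, CO 1 atm, toluene, 80 °C) should give the Weinreb amide 3-(benzyloxy)-2-hydroxy-N,4,5,6-tetramethoxy-N-methylbenzamide F1, with no alkyne present to compete with CO. An excess of lithium (4-methoxyphenyl)acetylide F2 (from 11 and n-BuLi, THF, −78 to 0 °C) would then add to F1, and the chelated adduct should collapse on dilute aqueous HCl quench to ynone 12, now isolated. Heating 12 with Et2NH in EtOH should pass through enaminone 13 and return to the route at flavone 14.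

Step 7. The 3-lithioflavone may open by β-elimination of the ring phenoxide, or the base may deprotonate the benzylic CH2 of the 8-benzyl ether before the borate captures the anion. The fallback sets out from 14 and uses electrophilic oxidation of the C2=C3 bond instead of deprotonation. Dimethyldioxirane (acetone–CH2Cl2, 0 °C) should give the racemic cis-fused epoxide 8-(benzyloxy)-2,3-epoxy-5,6,7-trimethoxy-2-(4-methoxyphenyl)chroman-4-one F3. Catalytic TsOH in CH2Cl2 should open the epoxide at C2 (cation stabilised by O1 and the anisyl group), and loss of the C3 proton gives the flavonol; the route is rejoined at 17.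

Step 5. The iodinating agent may oxidise the very electron-rich free phenol to quinonoid products, with loss of the para methoxy group, instead of substituting the ring. The fallback sets out from 7 and introduces iodine while the phenol is still masked. NIS in MeCN at rt should iodinate the only free ring position to give 1-(benzyloxy)-3-iodo-4,5,6-trimethoxy-2-(methoxymethoxy)benzene F4. Removal of the MOM group (cat. HCl, MeOH, 50 °C) then returns to the route at 9.

**Further compounds**
F1 | step 6 | 3-(benzyloxy)-2-hydroxy-N,4,5,6-tetramethoxy-N-methylbenzamide | CON(C)C(=O)c1c(O)c(OCc2ccccc2)c(OC)c(OC)c1OC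
F2 | step 6 | lithium (4-methoxyphenyl)acetylide | [Li]C#Cc1ccc(OC)cc1
F3 | step 7 | cis-8-(benzyloxy)-2,3-epoxy-5,6,7-trimethoxy-2-(4-methoxyphenyl)chroman-4-one (racemic, one enantiomer drawn) | COc1ccc(cc1)[C@@]12O[C@@H]1C(=O)c1c(OC)c(OC)c(OC)c(OCc3ccccc3)c1O2
F4 | step 5 | 1-(benzyloxy)-3-iodo-4,5,6-trimethoxy-2-(methoxymethoxy)benzene | COCOc1c(I)c(OC)c(OC)c(OC)c1OCc1ccccc1
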